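The hexamer (rings A–F joined by five CH2 groups) is cut at the ring B–ring C and ring D–ring E bridges, each at its bond to C-3 of ring B or E. The feature exploited is that this carbon sits ortho to the hydroxyl oxygens on C-2 and C-4 of those rings. In one operation a central ring C–ring D unit carrying a CH2SCH3 group on each ring is activated at sulfur, tethered to a ring B oxygen of two ring A–B dimers, and rearranged by a double [2,3]-sigmatropic shift of aryloxysulfonium ylides, forming both C–C bonds ortho-selectively and only between unlike fragments. The precursor is the bis(methylthiomethyl) hexaacetate of methylenebis(phlorobutyrophenone).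

Key step: step 6

Remark (locants and tautomers): in rings B and E, C-1 carries the CH2 to ring A (or F), C-2 an OH, C-3 is the free carbon, C-4 an OH, C-5 the butanoyl group and C-6 an OH. Rings A and F are written throughout in the enol tautomer used for the target, which has no stereocentre.

Remark (numbering and equivalents): compounds whose atoms remain in the target (1, 2, 4) are numbered as starting materials and stand on the Reactants lines. Step 1 builds two molecules of 2 into its product, so 2 stands there on the Reactants line and, for the second methyl group, once more on the line of reagents that add atoms. Reagents whose atoms are removed again are given with SMILES in the steps.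

Step 1
Reactants: 1 phlorobutyrophenone; 2 iodomethane (2.2 equiv)
Product: 3 butyrylfilicinic acid
Conditions: NaOMe (3 equiv), MeI (2.2 equiv in all), MeOH, 0 °C to rt; aq HCl, then extraction into aq NaHCO3, re-acidification and crystallisation
Reagents that add atoms: iodomethane (MeI), CI
Why: Double C-methylation of the phloroglucinol polyanion (dearomatising geminal alkylation, the classical entry to acylfilicinic acids), in which the second methyl group enters at the carbon already methylated because the resulting cross-conjugated triketone is a stabilised vinylogous acid, should give 3 with both methyl groups drawn from 2 (one counted on the Reactants line, the second on the reagent line); 3 is separated from mono- and over-methylated by-products through its solubility in aqueous NaHCO3.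

Step 2
Reactants: 3 butyrylfilicinic acid; 4 formaldehyde; 1 phlorobutyrophenone
Product: 6 ring A–ring B dimer (norflavaspidic acid type), via piperidinomethyl Mannich base 5 (not isolated)
Conditions: CH2O (37% aq, 1.05 equiv) premixed with piperidine (1.2 equiv), EtOH, 0 °C to rt; then 1 (3 equiv), 70 °C; aq HCl work-up
Reagents that add atoms: none
Why: Mannich reaction at the only free ring carbon (C-6) of 3 gives 5, which on warming loses piperidine to an exocyclic enone (quinone-methide-type acceptor) that is trapped by C-3 of 1 in a Michael/Friedel–Crafts alkylation; the secondary amine cannot form an enaminone with the triketone, and the excess of 1 holds back a second alkylation of ring B.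

Step 3
Reactants: 1 phlorobutyrophenone (4 equiv); 4 formaldehyde (1 equiv)
Product: 7 methylenebis(phlorobutyrophenone), the ring C–ring D dimer
Conditions: 1 (4 equiv), CH2O (37% aq, 1 equiv), 1% aq KOH, 0 °C to rt, 10 min; then cold aq HCl
Reagents that add atoms: none
Why: Base-mediated hydroxymethylation of one molecule of 1, loss of water to the quinone methide and conjugate addition of a second phenoxide of 1 (the classical formaldehyde coupling of acylphloroglucinols) should give the symmetrical dimer built from two molecules of 1, the excess of 1 (recovered) keeping chain growth to trimers low.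

Step 4
Reactants: 7 methylenebis(phlorobutyrophenone); 4 formaldehyde (3 equiv)
Product: 8 bis(methylthiomethyl) ring C–ring D dimer (hexaphenol)
Conditions: CH2O (37% aq, 3 equiv), NaSCH3 (4 equiv), AcOH (4 equiv), Et3N (0.2 equiv), EtOH, 50 °C, closed vessel
Reagents that add atoms: sodium methanethiolate (NaSCH3), C[S-].[Na+]
Why: This is the thiol variant of the phenol Mannich reaction (hydroxymethylation at the single free carbon of each ring, quinone methide formation, thia-Michael addition, once on each ring), in which the soft thiol in excess should outcompete ring carbons for the quinone methide so that further methylene bridging is suppressed.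

Step 5
Reactants: 8 bis(methylthiomethyl) ring C–ring D dimer (hexaphenol)
Product: 9 bis(methylthiomethyl) ring C–ring D dimer hexaacetate
Conditions: Ac2O (12 equiv), pyridine, DMAP (0.2 equiv), rt to 40 °C
Reagents that add atoms: acetic anhydride (Ac2O), CC(=O)OC(C)=O
Why: DMAP-catalysed O-acylation (Steglich-type acyl transfer) should cap all six phenols, the ring carbons being fully substituted and the sulfides inert to Ac2O; the acetates remove the internal hydroxyls that could capture activated sulfur or expel thiol, and make rings C and D electron-poor.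

Step 6
Reactants: 9 bis(methylthiomethyl) ring C–ring D dimer hexaacetate; 6 ring A–ring B dimer (2.3 equiv)
Product: 12 hexamer hexaacetate with SCH3 on the B–C and D–E bridge carbons (diastereomer mixture), via bis(chlorosulfonium) salt 10 (not isolated), via bis(aryloxysulfonium) salt 11 (not isolated)
Conditions: NCS (2.05 equiv), CH2Cl2, −78 °C; then 6 (2.3 equiv) in CH2Cl2/THF, −78 to −40 °C; then Et3N (8 equiv), −40 °C to rt
Reagents that add atoms: none
Why: NCS chlorinates each sulfide sulfur of 9 to the chlorosulfonium salt 10, the non-chelated hydroxyl at C-2 of ring B of 6 (para to the butanoyl group) displaces chloride to give the aryloxysulfonium salt 11, and Et3N removes a proton from the sulfur-bound benzylic CH2 so that the ylide carbon bonds to C-3 of ring B in a concerted [2,3]-sigmatropic shift with O–S cleavage, after which the cyclohexadienone tautomerises back to the phenol. The closest known reaction type is the ortho-alkylation of phenols through aryloxysulfonium ylides (the oxygen analogue of the Gassman aniline alkylation and a relative of the Sommelet–Hauser rearrangement), and any alpha-chloro sulfide formed by Pummerer-type collapse of 10 would ionise to a thionium ion whose Friedel–Crafts capture by the same ring B carbon leads to the same product. No ring is closed. The two new stereocentres at the CH(SCH3) bridge carbons have no controlling element and should form as a mixture of the meso and racemic diastereomers, which is of no consequence because both centres become CH2 in step 7. The step needs bond formation at C-3 of ring B only, secured because this is the sole unsubstituted ortho carbon (a shift to a substituted ortho carbon would give a dienone that cannot rearomatise, and oxysulfonium ions at ring A enol oxygens face only fully substituted neighbouring carbons and should revert by exchange faster than they rearrange), and it needs cross-coupling only, secured because rings C and D carry no free hydroxyl and NCS is consumed at −78 °C before 6 is added. Ylide formation at S-CH3, which would lead to a CH2–S–CH2 link, is disfavoured by the much lower acidity of that methyl group compared with the benzylic CH2 on the triacetoxy-acyl arene, and any acetyl transfer between phenol oxygens is harmless since all acetates are removed in step 8.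

Step 7
Reactants: 12 hexamer hexaacetate with SCH3 on the B–C and D–E bridge carbons
Product: 13 hexamer hexaacetate (acetates on rings C and D)
Conditions: Bu3SnH (6 equiv), AIBN (0.4 equiv, in portions), degassed toluene, 90 °C
Reagents that add atoms: none
Why: In this radical chain desulfurisation Bu3Sn radicals attack sulfur and release the doubly benzylic (diarylmethyl) radical, which abstracts hydrogen from Bu3SnH; aryl acetates, ketones and enols should not be touched, and both sulfur-bearing stereocentres become CH2.

Step 8
Reactants: 13 hexamer hexaacetate (acetates on rings C and D)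
Product: 14 target hexamer CNP0237140.0
Conditions: K2CO3 (12 equiv), degassed MeOH/THF, 0 °C, argon, short contact time; then cold 1 M HCl
Reagents that add atoms: none
Why: Base-mediated transesterification (methanolysis) should cleave the six aryl acetates, whose phenoxide leaving groups are stabilised by the ortho butanoyl groups; low temperature, short contact time and exclusion of air are meant to prevent base-induced exchange of the methylene bridges and oxidation of the polyphenol.

Compound list
1 | 1-(2,4,6-trihydroxyphenyl)butan-1-one (phlorobutyrophenone) | CCCC(=O)c1c(O)cc(O)cc1O | starting material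
2 | iodomethane | CI | starting material
3 | butyrylfilicinic acid, 2-butanoyl-3,5-dihydroxy-4,4-dimethylcyclohexa-2,5-dien-1-one | CCCC(=O)C1=C(O)C(C)(C)C(O)=CC1=O | intermediate
4 | formaldehyde | C=O | starting material
5 | Mannich base, 2-butanoyl-3,5-dihydroxy-4,4-dimethyl-6-(piperidin-1-ylmethyl)cyclohexa-2,5-dien-1-one (formed in the flask) | CCCC(=O)C1=C(O)C(C)(C)C(O)=C(CN2CCCCC2)C1=O | intermediate
6 | ring A–ring B dimer, 2-butanoyl-6-[(3-butanoyl-2,4,6-trihydroxyphenyl)methyl]-3,5-dihydroxy-4,4-dimethylcyclohexa-2,5-dien-1-one | CCCC(=O)C1=C(O)C(C)(C)C(O)=C(Cc2c(O)cc(O)c(C(=O)CCC)c2O)C1=O | intermediate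
7 | bis(3-butanoyl-2,4,6-trihydroxyphenyl)methane, methylenebis(phlorobutyrophenone) | CCCC(=O)c1c(O)cc(O)c(Cc2c(O)cc(O)c(C(=O)CCC)c2O)c1O | intermediate
8 | bis[3-butanoyl-2,4,6-trihydroxy-5-(methylsulfanylmethyl)phenyl]methane | CSCc1c(O)c(C(=O)CCC)c(O)c(Cc2c(O)c(CSC)c(O)c(C(=O)CCC)c2O)c1O | intermediate
9 | bis[2,4,6-triacetoxy-3-butanoyl-5-(methylsulfanylmethyl)phenyl]methane (key-step precursor) | CSCc1c(OC(C)=O)c(C(=O)CCC)c(OC(C)=O)c(Cc2c(OC(C)=O)c(CSC)c(OC(C)=O)c(C(=O)CCC)c2OC(C)=O)c1OC(C)=O | intermediate
10 | bis(S-chlorosulfonium) salt of 9 with succinimide anions (formed in the flask) | C[S+](Cl)Cc1c(OC(C)=O)c(C(=O)CCC)c(OC(C)=O)c(Cc2c(OC(C)=O)c(C[S+](C)Cl)c(OC(C)=O)c(C(=O)CCC)c2OC(C)=O)c1OC(C)=O.O=C1CCC(=O)[N-]1.O=C1CCC(=O)[N-]1 | intermediate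
11 | bis(aryloxysulfonium) dichloride, each sulfur bonded to O-2 of ring B or E of one unit of 6 (formed in the flask) | CCCC(=O)C1=C(O)C(C)(C)C(O)=C(Cc2c(O[S+](C)Cc3c(OC(C)=O)c(C(=O)CCC)c(OC(C)=O)c(Cc4c(OC(C)=O)c(C[S+](C)Oc5cc(O)c(C(=O)CCC)c(O)c5CC6=C(O)C(C)(C)C(O)=C(C(=O)CCC)C6=O)c(OC(C)=O)c(C(=O)CCC)c4OC(C)=O)c3OC(C)=O)cc(O)c(C(=O)CCC)c2O)C1=O.[Cl-].[Cl-] | intermediate
12 | hexamer with SCH3 on the B–C and D–E bridge carbons and acetates on rings C and D, mixture of diastereomers at the two sulfur-bearing carbons (key-step product) | CCCC(=O)C1=C(O)C(C)(C)C(O)=C(Cc2c(O)c(C(SC)c3c(OC(C)=O)c(Cc4c(OC(C)=O)c(C(SC)c5c(O)c(CC6=C(O)C(C)(C)C(O)=C(C(=O)CCC)C6=O)c(O)c(C(=O)CCC)c5O)c(OC(C)=O)c(C(=O)CCC)c4OC(C)=O)c(OC(C)=O)c(C(=O)CCC)c3OC(C)=O)c(O)c(C(=O)CCC)c2O)C1=O | intermediate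
13 | hexamer hexaacetate, all five bridges CH2, acetates on rings C and D | CCCC(=O)C1=C(O)C(C)(C)C(O)=C(Cc2c(O)c(Cc3c(OC(C)=O)c(Cc4c(OC(C)=O)c(Cc5c(O)c(CC6=C(O)C(C)(C)C(O)=C(C(=O)CCC)C6=O)c(O)c(C(=O)CCC)c5O)c(OC(C)=O)c(C(=O)CCC)c4OC(C)=O)c(OC(C)=O)c(C(=O)CCC)c3OC(C)=O)c(O)c(C(=O)CCC)c2O)C1=O | intermediate
14 | CNP0237140.0, hexamer of two butyrylfilicinic acid end rings and four phlorobutyrophenone rings joined by five CH2 groups | CCCC(=O)C1=C(O)C(C)(C)C(O)=C(Cc2c(O)c(Cc3c(O)c(Cc4c(O)c(Cc5c(O)c(CC6=C(O)C(C)(C)C(O)=C(C(=O)CCC)C6=O)c(O)c(C(=O)CCC)c5O)c(O)c(C(=O)CCC)c4O)c(O)c(C(=O)CCC)c3O)c(O)c(C(=O)CCC)c2O)C1=O | target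

Total step count: 8
Longest linear sequence: 6 steps (steps 3, 4, 5, 6, 7, 8, from 1 to 14)

Steps most likely to fail

Step 6. The chlorosulfonium centres may collapse by Pummerer-type alpha-chlorination before they are captured at oxygen, capture may take place at a ring A enol oxygen or through the ring B carbon on sulfur (an arylsulfonium that cannot rearrange), the ylide may form at the S-methyl group, or only one of the two sulfur centres may couple. The fallback gives up the oxygen tether and uses the thionium route deliberately. It sets out from 9, which with NCS (2.1 equiv) in CH2Cl2 at 0 °C to rt should give the bis(alpha-chloro sulfide) F1. ZnCl2 in CH2Cl2 at −20 °C in the presence of 6 (2.3 equiv) then ionises each C–Cl bond, and the thionium ions alkylate C-3 of ring B in a Friedel–Crafts reaction. The fallback comes back to the route at 12.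

Step 7. The radical chain may propagate poorly at a methyl sulfide, the acidic enols and phenols may consume tin hydride, heating may expel methanethiol toward a quinone methide, and tin residues may be hard to separate from a polyphenol. The fallback replaces the chain reaction by hydrogenolysis on a metal surface. It sets out from 12, which is stirred with Raney Ni (W-2, deactivated by brief heating in acetone) in EtOH/THF at rt to cleave both C–S bonds, and it comes back to the route at 13; no new compound arises (F0).

Step 8. Base may induce fragmentation and recombination of the methylene bridges (scrambling of chain length), methanolysis of the hindered acetates may stall, or the polyanion may be oxidised by air. The fallback changes the protecting group so that the last step is acidic. It sets out from 8, which with Boc2O, DMAP and Et3N in CH2Cl2 should give the hexakis(tert-butyl carbonate) F2. The coupling of step 6 with 6 then gives the bis(methylsulfanyl) hexamer carbonate F3, and Bu3SnH/AIBN as in step 7 gives the sulfur-free hexamer carbonate F4. Trifluoroacetic acid in CH2Cl2 at 0 °C removes the six carbonates, and the fallback comes back to the route at 14.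

Further compounds
F1 | step 6 | bis[2,4,6-triacetoxy-3-butanoyl-5-(chloro(methylsulfanyl)methyl)phenyl]methane (diastereomer mixture) | CSC(Cl)c1c(OC(C)=O)c(C(=O)CCC)c(OC(C)=O)c(Cc2c(OC(C)=O)c(C(Cl)SC)c(OC(C)=O)c(C(=O)CCC)c2OC(C)=O)c1OC(C)=O
F0 | step 7 | none | none
F2 | step 8 | hexakis(tert-butyl carbonate) of 8 | CSCc1c(OC(=O)OC(C)(C)C)c(C(=O)CCC)c(OC(=O)OC(C)(C)C)c(Cc2c(OC(=O)OC(C)(C)C)c(CSC)c(OC(=O)OC(C)(C)C)c(C(=O)CCC)c2OC(=O)OC(C)(C)C)c1OC(=O)OC(C)(C)C
F3 | step 8 | hexamer with SCH3 on the B–C and D–E bridge carbons and tert-butyl carbonates on rings C and D (diastereomer mixture) | CCCC(=O)C1=C(O)C(C)(C)C(O)=C(Cc2c(O)c(C(SC)c3c(OC(=O)OC(C)(C)C)c(Cc4c(OC(=O)OC(C)(C)C)c(C(SC)c5c(O)c(CC6=C(O)C(C)(C)C(O)=C(C(=O)CCC)C6=O)c(O)c(C(=O)CCC)c5O)c(OC(=O)OC(C)(C)C)c(C(=O)CCC)c4OC(=O)OC(C)(C)C)c(OC(=O)OC(C)(C)C)c(C(=O)CCC)c3OC(=O)OC(C)(C)C)c(O)c(C(=O)CCC)c2O)C1=O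
F4 | step 8 | hexamer with five CH2 bridges and tert-butyl carbonates on rings C and D | CCCC(=O)C1=C(O)C(C)(C)C(O)=C(Cc2c(O)c(Cc3c(OC(=O)OC(C)(C)C)c(Cc4c(OC(=O)OC(C)(C)C)c(Cc5c(O)c(CC6=C(O)C(C)(C)C(O)=C(C(=O)CCC)C6=O)c(O)c(C(=O)CCC)c5O)c(OC(=O)OC(C)(C)C)c(C(=O)CCC)c4OC(=O)OC(C)(C)C)c(OC(=O)OC(C)(C)C)c(C(=O)CCC)c3OC(=O)OC(C)(C)C)c(O)c(C(=O)CCC)c2O)C1=O
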